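**Retrosynthetic overview**
1. Both dihydrofuran rings (ring B and ring A) close last and together: global O‑demethylation, then two p‑quinone‑methide oxa‑cyclisations that make the C2–O bonds 2,3‑trans.
2. The two C2–aryl bonds come from 4‑methoxyphenyl Grignard additions to a bis(α‑chloro ether) made from bis(dimethyl acetal) 13; the CHO comes from an aryl bromide.
3. Key step: two‑fold enantioselective oxidative 1,2‑aryl shift (chiral λ3‑iodane, MeOH) on bis‑stilbene 11, which sets both diarylmethine centres (the future C3 of each ring).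
4. Bis‑stilbene 11 comes from two Heck couplings of 3,5‑dimethoxystyrene: first with iodoarene 8, then with the ring iodide 10.
5. All carbon comes from resorcinol, vinyl bromide and anisole (plus DMF for the formyl carbon).

Assumption: the eight‑atom limit is applied to each starting material as bought, protecting groups included, so methyl ethers are put on with MeI or belong to an eight‑atom material (anisole).
Assumption: the (R,R)‑lactate iodane is written as the reagent antipode that gives the (R,R) centres; the sense is checked once on stilbene 9 and the mirror‑image reagent is used if it proves opposite.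

**Step 1**
Reactants: 1 resorcinol
Product: 2 1,3-dimethoxybenzene
Conditions: MeI, K2CO3, acetone, reflux
Reagents that add atoms: iodomethane, CI
Why: Williamson O‑methylation of both phenols gives ethers that survive every step until the final BBr3 treatment.

**Step 2**
Reactants: 2 1,3-dimethoxybenzene; 3 vinyl bromide
Product: 5 3,5-dimethoxystyrene, via pinacol boronate 4 (not isolated)
Conditions: [Ir(OMe)(cod)]2 (1 mol%), dtbpy, B2pin2 (0.55 equiv), THF, 80 °C; then Pd(dppf)Cl2, aq K3PO4, vinyl bromide (1 M in THF), 60 °C, one pot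
Reagents that add atoms: bis(pinacolato)diboron, CC1(C)OB(OC1(C)C)B1OC(C)(C)C(C)(C)O1 (its boryl group is in 4 only)
Why: Sterically controlled Ir‑catalysed C–H borylation takes the only C–H meta to both OMe groups, and Suzuki–Miyaura coupling of the crude boronate with vinyl bromide gives the styrene.

**Step 3**
Reactants: 6 anisole
Product: 7 4-bromoanisole
Conditions: NBS, MeCN, rt
Reagents that add atoms: N-bromosuccinimide, O=C1CCC(=O)N1Br
Why: Electrophilic aromatic bromination of anisole in MeCN is highly para‑selective.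

**Step 4**
Reactants: 7 4-bromoanisole
Product: 8 4-bromo-2-iodoanisole
Conditions: NIS, TFA (0.3 equiv), MeCN, 60 °C
Reagents that add atoms: N-iodosuccinimide, O=C1CCC(=O)N1I
Why: With the para position blocked, acid‑activated NIS iodinates ortho to OMe (electrophilic aromatic iodination).

**Step 5**
Reactants: 5 3,5-dimethoxystyrene; 8 4-bromo-2-iodoanisole
Product: 9 4-bromo-2-[(E)-2-(3,5-dimethoxyphenyl)ethenyl]-1-methoxybenzene
Conditions: Pd(OAc)2 (3 mol%), n-Bu4NCl, Et3N, DMF, 80 °C, dark
Reagents that add atoms: none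
Why: Ligand‑free Mizoroki–Heck coupling inserts only into C–I (the C–Br bond is kept) and gives the (E)‑stilbene by syn‑insertion/syn‑β‑H elimination.

**Step 6**
Reactants: 9 (E)-stilbene
Product: 10 1-[(E)-2-(5-bromo-2-methoxyphenyl)ethenyl]-2-iodo-3,5-dimethoxybenzene
Conditions: NIS (1.05 equiv), MeCN–CH2Cl2, 0 °C, dark
Reagents that add atoms: N-iodosuccinimide, O=C1CCC(=O)N1I
Why: Electrophilic iodination goes to the doubly activated ring at the position ortho to the styryl arm (para to one OMe, ortho to the other), because the site between the two OMe groups is more hindered and the bromoanisole ring is far less nucleophilic.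

**Step 7**
Reactants: 10 aryl iodide; 5 3,5-dimethoxystyrene
Product: 11 1-[(E)-2-(5-bromo-2-methoxyphenyl)ethenyl]-2-[(E)-2-(3,5-dimethoxyphenyl)ethenyl]-3,5-dimethoxybenzene
Conditions: Pd(OAc)2 (5 mol%), n-Bu4NCl, Et3N, DMF, 90 °C, dark
Reagents that add atoms: none
Why: A second chemoselective Heck coupling at C–I (over the electron‑rich C–Br) installs the second (E)‑styryl arm on the neighbouring ring carbon.

**Step 8**
Reactants: 11 bis-stilbene
Product: 13 1-[(1R)-1-(5-bromo-2-methoxyphenyl)-2,2-dimethoxyethyl]-2-[(1R)-1-(3,5-dimethoxyphenyl)-2,2-dimethoxyethyl]-3,5-dimethoxybenzene, via mono-acetal stilbene 12 (not isolated)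
Conditions: (R,R)-ArI(OAc)2 [Ar = 2,6-bis((1-methoxy-1-oxopropan-2-yl)oxy)phenyl] (2.4 equiv), TfOH (4.8 equiv), MeOH (20 equiv), CH2Cl2, −78 → −40 °C; Et3N quench; chromatography to remove the unlike diastereomers
Reagents that add atoms: methanol, CO
Why: Proposed new method: the TfOH‑activated lactate‑derived chiral aryl‑λ3‑iodane adds to one face of each (E)‑stilbene, methanol opens the iodonium at the carbon carrying the more electron‑rich aryl (the 2,4‑dimethoxy face of the core for one alkene, the o‑anisyl ring for the other), that aryl migrates through a phenonium ion to the neighbouring carbon with loss of ArI (1,2‑aryl shift with inversion) and a second methanol traps the oxocarbenium ion, so both diarylmethine centres are set with the same topicity (R,R) under reagent control and are locked as non‑enolisable acetals, while the minor sense is drained into the separable R,S/S,R diastereomers; the closest known reactions are the racemic ArI(III)/MeOH oxidative rearrangement of stilbenes to diarylacetaldehyde acetals, the stereoselective rearrangement of 1,1‑diarylalkenes to α‑aryl ketones with lactate iodanes, and the enantioselective migratory geminal difluorination of β‑substituted styrenes with chiral aryl iodide catalysts.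

**Step 9**
Reactants: 13 bis(dimethyl acetal); 7 4-bromoanisole
Product: 16 1-[(1R)-1-(5-bromo-2-methoxyphenyl)-2-methoxy-2-(4-methoxyphenyl)ethyl]-2-[(1R)-1-(3,5-dimethoxyphenyl)-2-methoxy-2-(4-methoxyphenyl)ethyl]-3,5-dimethoxybenzene (epimer mixture at both CH(OMe)Ar carbons), via 4-methoxyphenylmagnesium bromide 14 (not isolated), via bis(α-chloro ether) 15 (not isolated)
Conditions: 7, Mg, THF, rt (gives 14); 13, AcCl (2.5 equiv), ZnBr2 (1 mol%), CH2Cl2, 0 °C, then evaporate (gives 15); crude 15 added to 14 (3 equiv), THF, −78 → −20 °C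
Reagents that add atoms: magnesium, [Mg] (in 14 only); acetyl chloride, CC(Cl)=O (its Cl is in 15 only)
Why: Acetal‑to‑α‑chloro‑ether exchange followed by fast Grignard substitution puts the 4‑methoxyphenyl group on each former acetal carbon without ever freeing the racemisation‑prone α,α‑diaryl aldehyde, and the new CH(OMe) centres need no control because they become sp2 in step 11.

**Step 10**
Reactants: 16 aryl bromide
Product: 18 3-[(1R)-1-{2-[(1R)-1-(3,5-dimethoxyphenyl)-2-methoxy-2-(4-methoxyphenyl)ethyl]-3,5-dimethoxyphenyl}-2-methoxy-2-(4-methoxyphenyl)ethyl]-4-methoxybenzaldehyde (epimer mixture as in 16), via aryllithium 17 (not isolated)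
Conditions: n-BuLi (1.1 equiv), THF, −78 °C, 10 min; DMF, −78 → 0 °C; aq NH4Cl
Reagents that add atoms: n-butyllithium, [Li]CCCC (its Li is in 17 only); N,N-dimethylformamide, CN(C)C=O
Why: Br–Li exchange at −78 °C is faster than any deprotonation of the ethers or methines, and formylation of the aryllithium with DMF puts the CHO para to the anisole oxygen.

**Step 11**
Reactants: 18 aldehyde
Product: 21 (2R,3R)-3-[(2R,3R)-3-(3,5-dihydroxyphenyl)-6-hydroxy-2-(4-hydroxyphenyl)-2,3-dihydro-1-benzofuran-4-yl]-2-(4-hydroxyphenyl)-2,3-dihydro-1-benzofuran-5-carbaldehyde, via heptaphenol bis(benzylic bromide) 19 (not isolated), via bis(p-quinone methide) 20 (not isolated)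
Conditions: BBr3 (20 equiv), CH2Cl2, −78 → 0 °C; pour into ice‑cold THF/H2O, then rt 2 h (mildly acidic)
Reagents that add atoms: boron tribromide, BrB(Br)Br (its Br is in 19 only)
Why: BBr3 cleaves the seven aryl methyl ethers and turns the two 4‑methoxybenzylic ethers into bromides, which on aqueous quench lose HBr to p‑quinone methides that are trapped 5‑exo by the neighbouring ortho phenols (biomimetic oxa‑1,6‑addition), each ring closing 2,3‑trans (R at C2) under control of the fixed C3 centre and any cis isomer equilibrating to trans in the acidic hold.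

**Compound list**
1 | resorcinol | Oc1cccc(O)c1 | starting material
2 | 1,3-dimethoxybenzene | COc1cccc(OC)c1 | intermediate
3 | vinyl bromide | C=CBr | starting material
4 | 2-(3,5-dimethoxyphenyl)-4,4,5,5-tetramethyl-1,3,2-dioxaborolane | COc1cc(OC)cc(c1)B1OC(C)(C)C(C)(C)O1 | intermediate
5 | 3,5-dimethoxystyrene | C=Cc1cc(OC)cc(OC)c1 | intermediate
6 | anisole | COc1ccccc1 | starting material
7 | 4-bromoanisole | COc1ccc(Br)cc1 | intermediate
8 | 4-bromo-2-iodoanisole | COc1ccc(Br)cc1I | intermediate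
9 | 4-bromo-2-[(E)-2-(3,5-dimethoxyphenyl)ethenyl]-1-methoxybenzene | COc1ccc(Br)cc1/C=C/c1cc(OC)cc(OC)c1 | intermediate
10 | 1-[(E)-2-(5-bromo-2-methoxyphenyl)ethenyl]-2-iodo-3,5-dimethoxybenzene | COc1ccc(Br)cc1/C=C/c1cc(OC)cc(OC)c1I | intermediate
11 | 1-[(E)-2-(5-bromo-2-methoxyphenyl)ethenyl]-2-[(E)-2-(3,5-dimethoxyphenyl)ethenyl]-3,5-dimethoxybenzene | COc1ccc(Br)cc1/C=C/c1cc(OC)cc(OC)c1/C=C/c1cc(OC)cc(OC)c1 | intermediate
12 | 1-[(E)-2-(5-bromo-2-methoxyphenyl)ethenyl]-2-[(1R)-1-(3,5-dimethoxyphenyl)-2,2-dimethoxyethyl]-3,5-dimethoxybenzene | COc1ccc(Br)cc1/C=C/c1cc(OC)cc(OC)c1[C@@H](c1cc(OC)cc(OC)c1)C(OC)OC | intermediate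
13 | 1-[(1R)-1-(5-bromo-2-methoxyphenyl)-2,2-dimethoxyethyl]-2-[(1R)-1-(3,5-dimethoxyphenyl)-2,2-dimethoxyethyl]-3,5-dimethoxybenzene | COc1ccc(Br)cc1[C@@H](c1cc(OC)cc(OC)c1[C@@H](c1cc(OC)cc(OC)c1)C(OC)OC)C(OC)OC | intermediate
14 | 4-methoxyphenylmagnesium bromide | COc1ccc([Mg]Br)cc1 | intermediate
15 | 1-[(1R)-1-(5-bromo-2-methoxyphenyl)-2-chloro-2-methoxyethyl]-2-[(1R)-2-chloro-1-(3,5-dimethoxyphenyl)-2-methoxyethyl]-3,5-dimethoxybenzene, epimer mixture at both CHCl carbons | COc1ccc(Br)cc1[C@@H](c1cc(OC)cc(OC)c1[C@@H](c1cc(OC)cc(OC)c1)C(Cl)OC)C(Cl)OC | intermediate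
16 | 1-[(1R)-1-(5-bromo-2-methoxyphenyl)-2-methoxy-2-(4-methoxyphenyl)ethyl]-2-[(1R)-1-(3,5-dimethoxyphenyl)-2-methoxy-2-(4-methoxyphenyl)ethyl]-3,5-dimethoxybenzene, epimer mixture at both CH(OMe)Ar carbons | COc1ccc(Br)cc1[C@@H](c1cc(OC)cc(OC)c1[C@@H](c1cc(OC)cc(OC)c1)C(OC)c1ccc(OC)cc1)C(OC)c1ccc(OC)cc1 | intermediate
17 | aryllithium from 16 (Li in place of Br), same stereochemistry | COc1ccc([Li])cc1[C@@H](c1cc(OC)cc(OC)c1[C@@H](c1cc(OC)cc(OC)c1)C(OC)c1ccc(OC)cc1)C(OC)c1ccc(OC)cc1 | intermediate
18 | 3-[(1R)-1-{2-[(1R)-1-(3,5-dimethoxyphenyl)-2-methoxy-2-(4-methoxyphenyl)ethyl]-3,5-dimethoxyphenyl}-2-methoxy-2-(4-methoxyphenyl)ethyl]-4-methoxybenzaldehyde, epimer mixture at both CH(OMe)Ar carbons | COc1ccc(C=O)cc1[C@@H](c1cc(OC)cc(OC)c1[C@@H](c1cc(OC)cc(OC)c1)C(OC)c1ccc(OC)cc1)C(OC)c1ccc(OC)cc1 | intermediate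
19 | 3-[(1R)-2-bromo-1-{2-[(1R)-2-bromo-1-(3,5-dihydroxyphenyl)-2-(4-hydroxyphenyl)ethyl]-3,5-dihydroxyphenyl}-2-(4-hydroxyphenyl)ethyl]-4-hydroxybenzaldehyde, epimer mixture at both CHBr carbons (held as aryloxyboranes until the quench) | Oc1ccc(C=O)cc1[C@@H](c1cc(O)cc(O)c1[C@@H](c1cc(O)cc(O)c1)C(Br)c1ccc(O)cc1)C(Br)c1ccc(O)cc1 | intermediate
20 | 3-[(1R)-1-{2-[(1R)-1-(3,5-dihydroxyphenyl)-2-(4-oxocyclohexa-2,5-dien-1-ylidene)ethyl]-3,5-dihydroxyphenyl}-2-(4-oxocyclohexa-2,5-dien-1-ylidene)ethyl]-4-hydroxybenzaldehyde | Oc1ccc(C=O)cc1[C@@H](c1cc(O)cc(O)c1[C@@H](c1cc(O)cc(O)c1)C=C1C=CC(=O)C=C1)C=C1C=CC(=O)C=C1 | intermediate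
21 | (2R,3R)-3-[(2R,3R)-3-(3,5-dihydroxyphenyl)-6-hydroxy-2-(4-hydroxyphenyl)-2,3-dihydro-1-benzofuran-4-yl]-2-(4-hydroxyphenyl)-2,3-dihydro-1-benzofuran-5-carbaldehyde (CNP0318276.1) | O=Cc1ccc2c(c1)[C@@H](c1cc(O)cc3c1[C@@H](c1cc(O)cc(O)c1)[C@H](c1ccc(O)cc1)O3)[C@H](c1ccc(O)cc1)O2 | target

**Totals**
Total steps: 11. Longest linear sequence: 9 (steps 1, 2, 5, 6, 7, 8, 9, 10, 11; the anisole branch 3, 4, 5 … 11 is equally long).

**Three steps most likely to fail**

Step 8 (the proposed new step). Facial selectivity of the chiral iodane on 1,2‑diarylalkenes is untested, the electron‑rich rings may be oxidised by I(III), and vicinal dimethoxylation can compete with the aryl shift. The fallback uses known chemistry and keeps the 1,2‑aryl shift. It sets out from 11: Shi‑type asymmetric epoxidation of both (E)‑alkenes (the L‑fructose‑derived ketone, Oxone, buffered MeCN/DMM/H2O, 0 °C) gives the all‑(S) bis‑epoxide F1, used crude because it is acid‑labile. A bulky aluminium Lewis acid (MABR, CH2Cl2, −78 °C) opens each oxirane at the carbon carrying the more electron‑rich aryl, and the aryl on the other carbon shifts anti (Meinwald rearrangement) to give the (R,R)‑dialdehyde F2. This is not isolated but acetalised in the cold with HC(OMe)3/MeOH/PPTS, which brings the route back at 13.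

Step 9. The oxocarbenium/α‑chloro ether sits next to very electron‑rich rings, so a seven‑membered Friedel–Crafts closure onto the 3,5‑dimethoxyphenyl ring or participation of an ortho OMe group may compete with the Grignard. The fallback sets out from 13: cold hydrolysis (TFA/H2O/CHCl3, 0 °C) gives the dialdehyde F3 (the same compound as F2). It is used at once, because its α‑centres are labile, with Grignard 14 and LaCl3·2LiCl in THF at −78 °C (carbonyl addition in place of substitution) to give the diol F4. NaH/MeI in THF then returns the route at 16.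

Step 11. Nine ethers must be cleaved while an aldehyde and, later, two quinone methides sit beside nucleophilic resorcinol rings, so aldehyde–resorcinol condensation or C‑alkylation may erode the yield. The fallback sets out from 16, which has no carbonyl: the same BBr3 demethylation and quinone‑methide ring closure gives the bromo bis(dihydrobenzofuran) pentaphenol F5. The formyl group is then introduced last by Pd‑catalysed reductive carbonylation (Pd(OAc)2, di(1‑adamantyl)‑n‑butylphosphine, CO/H2, TMEDA, toluene, 100 °C), which returns the route at 21.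

**Further compounds**
F1 | step 8 | (2S,3S)-2-(5-bromo-2-methoxyphenyl)-3-{2-[(2S,3S)-3-(3,5-dimethoxyphenyl)oxiran-2-yl]-3,5-dimethoxyphenyl}oxirane | COc1ccc(Br)cc1[C@@H]1O[C@H]1c1cc(OC)cc(OC)c1[C@@H]1O[C@H]1c1cc(OC)cc(OC)c1
F2 | step 8 | (2R)-2-(5-bromo-2-methoxyphenyl)-2-{2-[(1R)-1-(3,5-dimethoxyphenyl)-2-oxoethyl]-3,5-dimethoxyphenyl}acetaldehyde | COc1ccc(Br)cc1[C@@H](c1cc(OC)cc(OC)c1[C@@H](c1cc(OC)cc(OC)c1)C=O)C=O
F3 | step 9 | (2R)-2-(5-bromo-2-methoxyphenyl)-2-{2-[(1R)-1-(3,5-dimethoxyphenyl)-2-oxoethyl]-3,5-dimethoxyphenyl}acetaldehyde (identical with F2) | COc1ccc(Br)cc1[C@@H](c1cc(OC)cc(OC)c1[C@@H](c1cc(OC)cc(OC)c1)C=O)C=O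
F4 | step 9 | (2R)-2-(5-bromo-2-methoxyphenyl)-2-{2-[(1R)-1-(3,5-dimethoxyphenyl)-2-hydroxy-2-(4-methoxyphenyl)ethyl]-3,5-dimethoxyphenyl}-1-(4-methoxyphenyl)ethanol, epimer mixture at both carbinol carbons | COc1ccc(Br)cc1[C@@H](c1cc(OC)cc(OC)c1[C@@H](c1cc(OC)cc(OC)c1)C(O)c1ccc(OC)cc1)C(O)c1ccc(OC)cc1
F5 | step 11 | (2R,3R)-4-[(2R,3R)-5-bromo-2-(4-hydroxyphenyl)-2,3-dihydro-1-benzofuran-3-yl]-3-(3,5-dihydroxyphenyl)-2-(4-hydroxyphenyl)-2,3-dihydro-1-benzofuran-6-ol | Brc1ccc2c(c1)[C@@H](c1cc(O)cc3c1[C@@H](c1cc(O)cc(O)c1)[C@H](c1ccc(O)cc1)O3)[C@H](c1ccc(O)cc1)O2
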